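**Plan**

1. Retrosynthesis: the enol ether O–CH= bond is cut first (C–O coupling of a chiral benzylic alcohol with a (Z)-vinyl iodide). The alcohol goes back to the ketone encecalin, and the vinyl iodide is cut at its aryl–C2 bond (aryl Grignard reagent plus propargyl alcohol).
2. The pyran ring of encecalin (O1, C2, C3, C4, C4a, C8a) is not closed as such. It is grown from the five-membered ring of a racemic 2-isopropenyl-2,3-dihydrobenzofuran: the isopropenyl carbon is inserted between O1 and the old C2, and one hydrogen moves from the ring CH2 to the terminal CH2.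
3. What makes this possible: in that furan ring O1 sits on a carbon allylic to the isopropenyl group and is also a phenoxide oxygen para to the acetyl group (a good nucleofuge). The ring CH2 (future C4) is benzylic on the arene carbon para to the methoxy-bearing carbon, so ionization, hydrogen shift and re-closure at the dimethyl carbon are all open.
4. Forward order: the arene is bought; iodination and diene heteroannulation build the furan ring; ring expansion gives the chromene; the ketone is reduced; the two halves are joined by C–O coupling and desilylated.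
5. Stereochemistry: the (S) carbinol centre comes from ruthenium-catalysed asymmetric transfer hydrogenation and is not touched afterwards. The (Z) enol ether geometry comes from chelation-controlled anti-carbomagnesiation/iodination and a stereoretentive coupling.

Key step: step 3

Remark on the chemistry: compounds 1, 3, 8 and 10 are taken as catalogue compounds; the C2 stereocentre of the dihydrobenzofuran is erased in step 3, so that compound is made as the racemate.

**Route**

Step 1
Reactants: 1 1-(4-hydroxy-2-methoxyphenyl)ethan-1-one
Product: 2 1-(4-hydroxy-5-iodo-2-methoxyphenyl)ethan-1-one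
Conditions: NIS (1.05 equiv), TFA (10 mol %), MeCN, 0 °C to rt
Reagents that add atoms: N-iodosuccinimide, O=C1CCC(=O)N1I
Why: Electrophilic aromatic iodination, in which the hydroxyl group (ortho) and the methoxy group (para) both direct to C5 while C3 between the two oxygen substituents is hindered, so the iodine should mark the carbon that becomes C4a of the chromene.

Step 2
Reactants: 2 1-(4-hydroxy-5-iodo-2-methoxyphenyl)ethan-1-one; 3 isoprene
Product: 4 rac-1-[6-methoxy-2-(prop-1-en-2-yl)-2,3-dihydro-1-benzofuran-5-yl]ethan-1-one (6-methoxytremetone)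
Conditions: Pd(OAc)2 (5 mol %), n-Bu4NCl, NaHCO3, isoprene (5 equiv), DMF, 80 °C, sealed tube
Reagents that add atoms: none
Why: Larock-type heteroannulation of a 1,3-diene, in which the arylpalladium formed by oxidative addition inserts the unsubstituted vinyl group of isoprene and the phenoxide closes the resulting 2-methylallyl complex at its internal terminus to the five-membered ring, the C2 stereocentre being formed as a racemate, which is acceptable because step 3 destroys it.

Step 3
Reactants: 4 rac-1-[6-methoxy-2-(prop-1-en-2-yl)-2,3-dihydro-1-benzofuran-5-yl]ethan-1-one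
Product: 6 1-(7-methoxy-2,2-dimethyl-2H-chromen-6-yl)ethan-1-one (encecalin), via dienylphenol 5 (not isolated)
Conditions: Pd2(dba)3 (2.5 mol %), DPEphos (6 mol %), PhCO2H (10 mol %), toluene (0.05 M), 100 °C
Reagents that add atoms: none
Why: Proposed new method: zerovalent palladium should ionize the O1–C2 bond of 4, which is allylic to the isopropenyl group and releases a phenoxide stabilized by the para acetyl group; the 2-methylallyl palladium complex so formed can lose a benzylic β-hydrogen from C3 to give dienylphenol 5 and a palladium hydride, which adds back to the terminal CH2 of the diene to give the aryl-conjugated 3,3-dimethylallyl complex that the phenol oxygen closes at its tertiary terminus. The closest known reaction types are the Tsuji–Trost ionization of allyl aryl ethers, the palladium-catalysed 1,4-elimination of allylic esters and ethers to 1,3-dienes and the palladium hydride catalysed hydroalkoxylation of 1,3-dienes by phenols, here linked into one redox-neutral isomerization. The six-membered ring closes by O–C bond formation at the dimethyl-substituted terminus of the anti-configured allyl unit, with the new C3=C4 double bond inside the ring (endo mode), so that the five-membered ring has grown by the former isopropenyl carbon. No stereocentre is formed and the C2 centre of 4 is erased, which is why racemic 4 is used. The step needs the hydrogen to return to the diene terminus instead of the benzylic carbon and the oxygen to attack the tertiary carbon: conjugation of the new allyl unit with the arene (C4a is para to the methoxy-bearing C7), the impossibility of closure at the benzylic terminus and the reversibility of every C–O closure, which lets the material drain to the conjugated chromene as the most stable ether, should secure both.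

Step 4
Reactants: 6 1-(7-methoxy-2,2-dimethyl-2H-chromen-6-yl)ethan-1-one
Product: 7 (1S)-1-(7-methoxy-2,2-dimethyl-2H-chromen-6-yl)ethan-1-ol
Conditions: RuCl(p-cymene)[(S,S)-TsDPEN] (1 mol %), HCO2Na (5 equiv), MeOH/H2O 1:1, 40 °C; chromatography on Et3N-treated silica
Reagents that add atoms: none
Why: Noyori–Ikariya asymmetric transfer hydrogenation of an aryl methyl ketone, in which the (S,S)-TsDPEN ruthenium hydride delivers hydride to the Re face of the carbonyl through the CH/π-organized six-membered transition state and so sets the (S) carbinol centre, while the non-acidic formate medium spares the ionization-prone benzylic alcohol and the chromene double bond.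

Step 5
Reactants: 8 2-bromo-5-methylphenol
Product: 9 1-bromo-2-(methoxymethoxy)-4-methylbenzene
Conditions: MOMCl, i-Pr2NEt, CH2Cl2, 0 °C to rt
Reagents that add atoms: chloromethyl methyl ether, COCCl
Why: Williamson-type O-alkylation of the phenol gives the MOM acetal, which masks the acidic hydroxyl group for the Grignard step.

Step 6
Reactants: 9 1-bromo-2-(methoxymethoxy)-4-methylbenzene; 10 prop-2-yn-1-ol
Product: 13 (2Z)-3-iodo-2-[2-(methoxymethoxy)-4-methylphenyl]prop-2-en-1-ol, via aryl Grignard reagent 11 (not isolated), via oxamagnesacycle 12 (not isolated)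
Conditions: Mg, THF, 40 °C; then ClMgOCH2C≡CH (from 10, i-PrMgCl 1.0 equiv), CuI (10 mol %), THF/toluene, 0 °C to rt; then I2, −20 °C
Reagents that add atoms: iodine, II
Why: Copper-catalysed anti-carbomagnesiation of the magnesium propargylic alkoxide places the aryl group on C2 and magnesium on C3 cis to the CH2O group in the five-membered chelate 12, and iodinolysis with retention then fixes iodine cis to CH2OH and trans to the aryl group, which is the geometry needed for the enol ether.

Step 7
Reactants: 13 (2Z)-3-iodo-2-[2-(methoxymethoxy)-4-methylphenyl]prop-2-en-1-ol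
Product: 14 2-[(1Z)-3-hydroxy-1-iodoprop-1-en-2-yl]-5-methylphenol
Conditions: HCl (cat.), MeOH, 45 °C
Reagents that add atoms: none
Why: Acid-catalysed acetal exchange with methanol removes the MOM group at a stage that still tolerates acid, which the final enol ether would not.

Step 8
Reactants: 14 2-[(1Z)-3-hydroxy-1-iodoprop-1-en-2-yl]-5-methylphenol
Product: 15 {[(2Z)-3-iodo-2-{4-methyl-2-[(triisopropylsilyl)oxy]phenyl}prop-2-en-1-yl]oxy}(triisopropyl)silane
Conditions: TIPSOTf (2.4 equiv), 2,6-lutidine, CH2Cl2, 0 °C
Reagents that add atoms: triisopropylsilyl trifluoromethanesulfonate, CC(C)[Si](C(C)C)(C(C)C)OS(=O)(=O)C(F)(F)F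
Why: Silylation of both hydroxyl groups, with the bulky TIPS group chosen because the aryl silyl ether should then resist silyl transfer to the cesium alkoxide of step 9 and both groups leave with fluoride under non-acidic conditions.

Step 9
Reactants: 7 (1S)-1-(7-methoxy-2,2-dimethyl-2H-chromen-6-yl)ethan-1-ol; 15 {[(2Z)-3-iodo-2-{4-methyl-2-[(triisopropylsilyl)oxy]phenyl}prop-2-en-1-yl]oxy}(triisopropyl)silane
Product: 16 6-[(1S)-1-{[(1Z)-2-{4-methyl-2-[(triisopropylsilyl)oxy]phenyl}-3-[(triisopropylsilyl)oxy]prop-1-en-1-yl]oxy}ethyl]-7-methoxy-2,2-dimethyl-2H-chromene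
Conditions: CuI (10 mol %), 3,4,7,8-tetramethyl-1,10-phenanthroline (20 mol %), Cs2CO3 (2 equiv), 15 (1.3 equiv), toluene, 85 °C
Reagents that add atoms: none
Why: Ullmann-type copper-catalysed C–O cross-coupling of an alcohol with a vinyl iodide, which proceeds with retention of the alkene geometry and does not touch the carbinol C–O bond, so the (Z) enol ether and the (S) centre should both be carried over.

Step 10
Reactants: 16 6-[(1S)-1-{[(1Z)-2-{4-methyl-2-[(triisopropylsilyl)oxy]phenyl}-3-[(triisopropylsilyl)oxy]prop-1-en-1-yl]oxy}ethyl]-7-methoxy-2,2-dimethyl-2H-chromene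
Product: 17 2-[(1Z)-3-hydroxy-1-{[(1S)-1-(7-methoxy-2,2-dimethyl-2H-chromen-6-yl)ethyl]oxy}prop-1-en-2-yl]-5-methylphenol
Conditions: TBAF (2.5 equiv), THF, 0 °C to rt; pH 7 phosphate buffer work-up
Reagents that add atoms: none
Why: Fluoride-mediated desilylation cleaves the aryl and the primary silyl ether under basic conditions that should leave the acid-labile enol ether and the doubly activated benzylic ether intact.

**Compound list**

1 | 1-(4-hydroxy-2-methoxyphenyl)ethan-1-one | CC(=O)c1ccc(O)cc1OC | starting material
2 | 1-(4-hydroxy-5-iodo-2-methoxyphenyl)ethan-1-one | CC(=O)c1cc(I)c(O)cc1OC | intermediate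
3 | isoprene (2-methylbuta-1,3-diene) | C=CC(C)=C | starting material
4 | rac-1-[6-methoxy-2-(prop-1-en-2-yl)-2,3-dihydro-1-benzofuran-5-yl]ethan-1-one (racemate) | CC(=O)c1cc2CC(C(C)=C)Oc2cc1OC | intermediate
5 | 1-{4-hydroxy-2-methoxy-5-[(1E)-3-methylbuta-1,3-dien-1-yl]phenyl}ethan-1-one | CC(=O)c1cc(/C=C/C(C)=C)c(O)cc1OC | intermediate (not isolated)
6 | 1-(7-methoxy-2,2-dimethyl-2H-chromen-6-yl)ethan-1-one (encecalin) | CC(=O)c1cc2C=CC(C)(C)Oc2cc1OC | intermediate
7 | (1S)-1-(7-methoxy-2,2-dimethyl-2H-chromen-6-yl)ethan-1-ol | COc1cc2c(cc1[C@H](C)O)C=CC(C)(C)O2 | intermediate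
8 | 2-bromo-5-methylphenol | Cc1ccc(Br)c(O)c1 | starting material
9 | 1-bromo-2-(methoxymethoxy)-4-methylbenzene | COCOc1cc(C)ccc1Br | intermediate
10 | prop-2-yn-1-ol | C#CCO | starting material
11 | [2-(methoxymethoxy)-4-methylphenyl]magnesium bromide | COCOc1cc(C)ccc1[Mg]Br | intermediate (not isolated)
12 | 4-[2-(methoxymethoxy)-4-methylphenyl]-2,5-dihydro-1,2-oxamagnesole | COCOc1cc(C)ccc1C1=C[Mg]OC1 | intermediate (not isolated)
13 | (2Z)-3-iodo-2-[2-(methoxymethoxy)-4-methylphenyl]prop-2-en-1-ol | OC/C(=C\I)c1ccc(C)cc1OCOC | intermediate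
14 | 2-[(1Z)-3-hydroxy-1-iodoprop-1-en-2-yl]-5-methylphenol | OC/C(=C\I)c1ccc(C)cc1O | intermediate
15 | {[(2Z)-3-iodo-2-{4-methyl-2-[(triisopropylsilyl)oxy]phenyl}prop-2-en-1-yl]oxy}(triisopropyl)silane | CC(C)[Si](C(C)C)(C(C)C)OC/C(=C\I)c1ccc(C)cc1O[Si](C(C)C)(C(C)C)C(C)C | intermediate
16 | 6-[(1S)-1-{[(1Z)-2-{4-methyl-2-[(triisopropylsilyl)oxy]phenyl}-3-[(triisopropylsilyl)oxy]prop-1-en-1-yl]oxy}ethyl]-7-methoxy-2,2-dimethyl-2H-chromene | COc1cc2c(cc1[C@H](C)O/C=C(\CO[Si](C(C)C)(C(C)C)C(C)C)c1ccc(C)cc1O[Si](C(C)C)(C(C)C)C(C)C)C=CC(C)(C)O2 | intermediate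
17 | 2-[(1Z)-3-hydroxy-1-{[(1S)-1-(7-methoxy-2,2-dimethyl-2H-chromen-6-yl)ethyl]oxy}prop-1-en-2-yl]-5-methylphenol | COc1cc2c(cc1[C@H](C)O/C=C(\CO)c1ccc(C)cc1O)C=CC(C)(C)O2 | target

**Totals**

Total step count: 10. Longest linear sequence: 6 steps (steps 1, 2, 3, 4, 9, 10; the other branch, steps 5, 6, 7, 8, 9, 10, is equally long).

**Steps most likely to fail**

Step 3 (Proposed new method). The allyl palladium phenoxide ion pair may simply re-close to 4 faster than it loses the benzylic hydrogen, so that nothing happens. Dienylphenol 5 may also accumulate or oligomerize by intermolecular hydroalkoxylation. The first allyl unit may close at its primary terminus to a seven-membered ether, or the palladium hydride may move the isopropenyl double bond into the furan ring and aromatize it. The fallback uses known chemistry and closes the six-membered ring directly, without ring expansion. It sets out from 2: a Heck reaction with 2-methylbut-3-en-2-ol (Pd(OAc)2, P(o-tol)3, Et3N, MeCN, 80 °C) should give 1-{4-hydroxy-5-[(1E)-3-hydroxy-3-methylbut-1-en-1-yl]-2-methoxyphenyl}ethan-1-one F1. Brief heating of F1 with PPTS in toluene should ionize the tertiary allylic alcohol to an allyl cation that equilibrates its geometry and is captured by the phenol oxygen at the dimethyl-substituted terminus with loss of water. The fallback comes back to the route at 6.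

Step 9. The hindered secondary alkoxide may couple slowly, which would let side processes take over: oxidation of the alcohol by β-hydride loss at copper, proto-deiodination of the vinyl iodide, silyl transfer from the aryl silyl ether to the alkoxide, or heterolysis of the doubly activated benzylic C–O bond of the product with O-to-C migration. The fallback forms the O–C(sp) bond first and the aryl–alkene bond last. It sets out from 7:
- Deprotonation with KH in THF and addition of trichloroethylene should give the dichlorovinyl ether 6-[(1S)-1-{[(E)-1,2-dichloroethenyl]oxy}ethyl]-7-methoxy-2,2-dimethyl-2H-chromene F2.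
- n-BuLi (2.2 equiv, THF, −78 °C) should convert F2 into the lithium alkynyl ether lithium 2-[(1S)-1-(7-methoxy-2,2-dimethyl-2H-chromen-6-yl)ethoxy]ethynide F3, which is trapped with paraformaldehyde to give 3-[(1S)-1-(7-methoxy-2,2-dimethyl-2H-chromen-6-yl)ethoxy]prop-2-yn-1-ol F4; this is kept below room temperature.
- Silylation with TIPSCl and imidazole gives triisopropyl({3-[(1S)-1-(7-methoxy-2,2-dimethyl-2H-chromen-6-yl)ethoxy]prop-2-yn-1-yl}oxy)silane F5.
- Syn-hydroboration with Cy2BH (THF, 0 °C) should put boron on the carbon β to oxygen and hydrogen on the oxygen-bearing carbon, giving the alkenylborane dicyclohexyl[(1Z)-1-{[(1S)-1-(7-methoxy-2,2-dimethyl-2H-chromen-6-yl)ethyl]oxy}-3-[(triisopropylsilyl)oxy]prop-1-en-2-yl]borane F6, which is used without isolation.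
- Suzuki–Miyaura coupling of F6 (Pd(dppf)Cl2, aqueous K3PO4, THF, 50 °C) with the aryl bromide (2-bromo-5-methylphenoxy)tri(propan-2-yl)silane F7, made from 8 with TIPSCl and imidazole, proceeds with retention and so places the aryl group trans to the ether oxygen.

The fallback comes back to the route at 16.

Step 6. The ortho-alkoxy aryl Grignard reagent may add sluggishly to the magnesium propargylic alkoxide, so that protonation of the reagent, its copper-mediated homocoupling or aryl delivery to C3 erodes the outcome. The fallback makes the aryl–C2 bond by syn-carbopalladation and lets a silyl group hold the place of the iodine. It sets out from 9: a reductive Heck reaction (hydroarylation) with 3-(trimethylsilyl)prop-2-yn-1-ol (Pd(OAc)2, PPh3, HCO2H/piperidine, DMF, 80 °C) should add the aryl group to the alkyne carbon remote from silicon and hydrogen cis to it, giving (2Z)-2-[2-(methoxymethoxy)-4-methylphenyl]-3-(trimethylsilyl)prop-2-en-1-ol F8. Iododesilylation of F8 with NIS in MeCN at 0 °C proceeds with retention. The fallback comes back to the route at 13.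

**Further compounds**

F1 | step 3 | 1-{4-hydroxy-5-[(1E)-3-hydroxy-3-methylbut-1-en-1-yl]-2-methoxyphenyl}ethan-1-one | CC(=O)c1cc(/C=C/C(C)(C)O)c(O)cc1OC
F2 | step 9 | 6-[(1S)-1-{[(E)-1,2-dichloroethenyl]oxy}ethyl]-7-methoxy-2,2-dimethyl-2H-chromene | COc1cc2c(cc1[C@H](C)O/C(Cl)=C\Cl)C=CC(C)(C)O2
F3 | step 9 | lithium 2-[(1S)-1-(7-methoxy-2,2-dimethyl-2H-chromen-6-yl)ethoxy]ethynide | COc1cc2c(cc1[C@H](C)OC#C[Li])C=CC(C)(C)O2
F4 | step 9 | 3-[(1S)-1-(7-methoxy-2,2-dimethyl-2H-chromen-6-yl)ethoxy]prop-2-yn-1-ol | COc1cc2c(cc1[C@H](C)OC#CCO)C=CC(C)(C)O2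
F5 | step 9 | triisopropyl({3-[(1S)-1-(7-methoxy-2,2-dimethyl-2H-chromen-6-yl)ethoxy]prop-2-yn-1-yl}oxy)silane | COc1cc2c(cc1[C@H](C)OC#CCO[Si](C(C)C)(C(C)C)C(C)C)C=CC(C)(C)O2
F6 | step 9 | dicyclohexyl[(1Z)-1-{[(1S)-1-(7-methoxy-2,2-dimethyl-2H-chromen-6-yl)ethyl]oxy}-3-[(triisopropylsilyl)oxy]prop-1-en-2-yl]borane | COc1cc2c(cc1[C@H](C)O/C=C(\CO[Si](C(C)C)(C(C)C)C(C)C)B(C1CCCCC1)C1CCCCC1)C=CC(C)(C)O2
F7 | step 9 | (2-bromo-5-methylphenoxy)tri(propan-2-yl)silane | Cc1ccc(Br)c(O[Si](C(C)C)(C(C)C)C(C)C)c1
F8 | step 6 | (2Z)-2-[2-(methoxymethoxy)-4-methylphenyl]-3-(trimethylsilyl)prop-2-en-1-ol | C[Si](C)(C)/C=C(\CO)c1ccc(C)cc1OCOC
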